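**Strategy.** The route rests on cutting the C3–C4 sigma bond of the fifth isoprene unit counted from the quinone ring: the methyl-bearing sp2 carbon of the fifth trisubstituted alkene against its allylic CH2. An invertive Zweifel olefination forms it. A (Z)-α-methylalkenyllithium carrying the protected hydroquinone ring and four prenyl units adds to a C26 homoallylic pinacol boronate carrying the (S) stereocentre. Iodine triggers 1,2-migration of the tail from boron to carbon, and anti elimination delivers the E alkene. The step exploits the 1,5-diene spacing: C4 is a primary, unbranched CH2 that migrates cleanly, and the Z iodide comes from an aldehyde in one Wittig step.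

Key step: step 14

Remark on the chemistry: the quinone is carried as its hydroquinone tetramethyl ether and released last; (R)-citronellyl bromide supplies the chain stereocentre, whose descriptor becomes S in the target only because the CIP ranks of its two chains swap on chain extension.

**Step 1**
Reactants: 1 (2E,6E,10E)-geranylgeraniol
Product: 2 (2E,6E,10E)-geranylgeranyl bromide
Conditions: PBr3, Et2O, −10 → 0 °C
Reagents that add atoms: phosphorus tribromide BrP(Br)Br
Why: Bromination of a primary allylic alcohol with PBr3 is an SN2 displacement of the phosphite ester at C1 and should leave the three E alkenes untouched.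

**Step 2**
Reactants: 3 2,3,4,5-tetramethoxytoluene; 2 (2E,6E,10E)-geranylgeranyl bromide
Product: 6 1-[(2E,6E,10E)-geranylgeranyl]-2,3,4,5-tetramethoxy-6-methylbenzene, via aryllithium 4 (not isolated), via arylcopper 5 (not isolated)
Conditions: n-BuLi, TMEDA, hexane, 0 °C → rt; CuBr·SMe2, THF, −40 °C; then 2, −40 → 0 °C
Reagents that add atoms: none
Why: Methoxy-directed ortho-lithiation takes the only ring hydrogen, and the derived arylcopper should alkylate the primary allylic bromide at C1 (SN2-type allylic substitution) with retention of the 2E geometry.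

**Step 3**
Reactants: 6 1-[(2E,6E,10E)-geranylgeranyl]-2,3,4,5-tetramethoxy-6-methylbenzene
Product: 7 (2E,6E,10E,14E)-2,6,10,14-tetramethyl-16-(2,3,4,5-tetramethoxy-6-methylphenyl)hexadeca-2,6,10,14-tetraen-1-ol
Conditions: SeO2 (cat.), t-BuOOH, salicylic acid (cat.), CH2Cl2, 0 °C → rt, stopped at partial conversion
Reagents that add atoms: tert-butyl hydroperoxide CC(C)(C)OO (oxygen, relayed by SeO2)
Why: Sharpless SeO2/t-BuOOH allylic oxidation (ene reaction, then [2,3]-sigmatropic shift) should pick the E methyl of the terminal, most accessible trisubstituted alkene and give the E allylic alcohol.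

**Step 4**
Reactants: 7 the ω-allylic alcohol
Product: 8 1-[(2E,6E,10E,14E)-16-bromo-3,7,11,15-tetramethylhexadeca-2,6,10,14-tetraen-1-yl]-2,3,4,5-tetramethoxy-6-methylbenzene
Conditions: CBr4, PPh3, CH2Cl2, 0 °C
Reagents that add atoms: carbon tetrabromide BrC(Br)(Br)Br
Why: Appel bromination converts the primary allylic alcohol under neutral conditions by SN2 attack of bromide on the alkoxyphosphonium ion.

**Step 5**
Reactants: 8 the ω-allylic bromide
Product: 10 (4E,8E,12E,16E)-4,8,12,16-tetramethyl-18-(2,3,4,5-tetramethoxy-6-methylphenyl)octadeca-4,8,12,16-tetraenal, via N-tert-butyl imine 9 (not isolated)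
Conditions: N-tert-butylethanimine, LiN(i-Pr)2, THF, 0 °C; then 8, −78 → 0 °C; aq. oxalic acid, Et2O, rt
Reagents that add atoms: N-tert-butylethanimine CC=NC(C)(C)C (two carbons); water O (aldehyde oxygen)
Why: Metalloenamine (aza-enolate) alkylation of the lithiated acetaldehyde imine should displace the primary allylic bromide at carbon, and mild aqueous acid then hydrolyses imine 9 to the aldehyde.

**Step 6**
Reactants: 10 the C2-extended aldehyde
Product: 11 1-[(2E,6E,10E,14E,18Z)-19-iodo-3,7,11,15-tetramethylicosa-2,6,10,14,18-pentaen-1-yl]-2,3,4,5-tetramethoxy-6-methylbenzene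
Conditions: [Ph3PEt]I, n-BuLi, THF, rt; I2, −78 °C; NaN(SiMe3)2, −20 °C; then 10, −78 → −20 °C
Reagents that add atoms: ethyltriphenylphosphonium iodide CC[P+](c1ccccc1)(c1ccccc1)c1ccccc1.[I-] (CH3–C unit); iodine II
Why: Stork–Zhao-type Wittig olefination with the non-stabilised α-iodoethylidene ylide forms the cis-oxaphosphetane under kinetic control and should give the Z iodoalkene (iodine cis to the chain).

**Step 7**
Reactants: 12 (2E,6E)-farnesol
Product: 13 (2E,6E)-farnesyl tert-butyldimethylsilyl ether
Conditions: TBSCl, imidazole, DMF, rt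
Reagents that add atoms: tert-butyldimethylsilyl chloride CC(C)(C)[Si](C)(C)Cl
Why: Standard imidazole-mediated silylation of a primary alcohol.

**Step 8**
Reactants: 13 farnesyl TBS ether
Product: 14 (2E,6E,10E)-12-(tert-butyldimethylsilyloxy)-2,6,10-trimethyldodeca-2,6,10-trien-1-ol
Conditions: SeO2 (cat.), t-BuOOH, salicylic acid (cat.), CH2Cl2, 0 °C → rt
Reagents that add atoms: tert-butyl hydroperoxide CC(C)(C)OO (oxygen, relayed by SeO2)
Why: Sharpless SeO2/t-BuOOH allylic oxidation should again select the E methyl of the terminal trisubstituted alkene.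

**Step 9**
Reactants: 14 the ω-hydroxy farnesyl TBS ether
Product: 15 (2E,6E,10E)-12-bromo-1-(tert-butyldimethylsilyloxy)-3,7,11-trimethyldodeca-2,6,10-triene
Conditions: CBr4, PPh3, CH2Cl2, 0 °C
Reagents that add atoms: carbon tetrabromide BrC(Br)(Br)Br
Why: Appel bromination of the primary allylic alcohol is neutral and should leave the silyl ether intact.

**Step 10**
Reactants: 16 (R)-citronellyl bromide [(6R)-8-bromo-2,6-dimethyloct-2-ene]; 15 the ω-bromo farnesyl TBS ether
Product: 18 tert-butyldimethylsilyl ether of (2E,6E,10E,15S)-3,7,11,15,19-pentamethylicosa-2,6,10,18-tetraen-1-ol, via citronellylmagnesium bromide 17 (not isolated)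
Conditions: Mg, THF, 40 °C; then 15, Li2CuCl4 (cat.), THF, −78 → 0 °C
Reagents that add atoms: none
Why: Kochi-type copper-catalysed Grignard coupling (Li2CuCl4) should substitute the primary allylic bromide at its CH2 with retention of the E alkene, and the stereocentre of 16, which is not at a reacting carbon, is carried over unchanged as the future (S) centre.

**Step 11**
Reactants: 18 the C25 TBS ether
Product: 19 (2E,6E,10E,15S)-3,7,11,15,19-pentamethylicosa-2,6,10,18-tetraen-1-ol
Conditions: Bu4NF, THF, 0 °C → rt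
Reagents that add atoms: none
Why: Fluoride-induced cleavage of the Si–O bond (desilylation) frees the allylic alcohol.

**Step 12**
Reactants: 19 the C25 allylic alcohol
Product: 20 (2E,6E,10E,15S)-1-bromo-3,7,11,15,19-pentamethylicosa-2,6,10,18-tetraene
Conditions: PBr3, Et2O, −10 → 0 °C
Reagents that add atoms: phosphorus tribromide BrP(Br)Br
Why: SN2 bromination of the primary allylic alcohol with PBr3, as in step 1.

**Step 13**
Reactants: 20 the C25 allylic bromide
Product: 21 2-[(3E,7E,11E,16S)-4,8,12,16,20-pentamethylhenicosa-3,7,11,19-tetraen-1-yl]-4,4,5,5-tetramethyl-1,3,2-dioxaborolane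
Conditions: CH2(Bpin)2, NaOt-Bu, THF, rt
Reagents that add atoms: bis(pinacolatoboryl)methane CC1(C)OB(CB2OC(C)(C)C(C)(C)O2)OC1(C)C
Why: Morken deborylative alkylation: tert-butoxide removes one boron of the geminal bis(boronate) to give an α-boryl carbanion that should displace the primary allylic bromide by SN2, adding the CH2–Bpin unit.

**Step 14**
Reactants: 11 the (18Z)-alkenyl iodide; 21 the homoallylic pinacol boronate
Product: 25 1-[(2E,6E,10E,14E,18E,22E,26E,30E,35S)-3,7,11,15,19,23,27,31,35,39-decamethyltetraconta-2,6,10,14,18,22,26,30,38-nonaen-1-yl]-2,3,4,5-tetramethoxy-6-methylbenzene, via alkenyllithium 22 (not isolated), via lithium boronate complex 23 (not isolated), via β-iodoboronic ester 24 (not isolated)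
Conditions: 11, t-BuLi (2 equiv), THF, −78 °C; then 21, −78 °C; I2 (1 equiv), THF, −78 °C; NaOMe, MeOH, −78 °C → rt
Reagents that add atoms: none
Why: Iodine–lithium exchange on 11 with retention gives alkenyllithium 22, which adds to boron of 21 to give boronate complex 23, so the two halves are first tied together through boron. Iodine then attacks the electron-rich alkenyl double bond of 23 and the primary homoallyl group migrates from boron to the methyl-bearing carbon anti to the iodonium ion, which forms the new carbon–carbon bond and gives β-iodoboronic ester 24. Methoxide adds to boron and triggers anti elimination of boron and iodide, so the net result is inversion at the alkenyl carbon and the Z iodide should become the E trisubstituted alkene. No ring is closed and no stereocentre remains from the step: the two transient centres of 24 are set by the anti addition and erased by the elimination, and the remote (S) centre is not involved. The step needs geometric fidelity and chemoselectivity: the α-alkyl alkenyllithium is configurationally stable at −78 °C, both stereochemical events are stereospecific, and the anionic boronate alkene is far more nucleophilic than the eight neutral trisubstituted alkenes, so one equivalent of iodine at −78 °C should react only there. The closest known reaction type is the Zweifel olefination of alkenyllithiums with primary alkyl pinacol boronates to give trisubstituted alkenes.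

**Step 15**
Reactants: 25 the tetramethyl hydroquinone ether
Product: 26 2,3-dimethoxy-5-methyl-6-[(2E,6E,10E,14E,18E,22E,26E,30E,35S)-3,7,11,15,19,23,27,31,35,39-decamethyltetraconta-2,6,10,14,18,22,26,30,38-nonaen-1-yl]cyclohexa-2,5-diene-1,4-dione (CNP0144872.1)
Conditions: (NH4)2Ce(NO3)6, MeCN/H2O/CH2Cl2, 0 °C
Reagents that add atoms: water O (both carbonyl oxygens)
Why: Oxidative demethylation with (NH4)2Ce(NO3)6: one-electron oxidation of the electron-rich arene, attack of water at the two para methoxy-bearing carbons and loss of methanol should give the para-quinone, while the isolated alkenes survive the short exposure at 0 °C.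

**Compound list**

1 | (2E,6E,10E)-geranylgeraniol | OC/C=C(\C)CC/C=C(\C)CC/C=C(\C)CCC=C(C)C | starting material
2 | (2E,6E,10E)-geranylgeranyl bromide | BrC/C=C(\C)CC/C=C(\C)CC/C=C(\C)CCC=C(C)C | intermediate
3 | 2,3,4,5-tetramethoxytoluene | COc1cc(C)c(OC)c(OC)c1OC | starting material
4 | 2,3,4,5-tetramethoxy-6-methylphenyllithium | COc1c([Li])c(C)c(OC)c(OC)c1OC | intermediate (not isolated)
5 | (2,3,4,5-tetramethoxy-6-methylphenyl)copper | COc1c([Cu])c(C)c(OC)c(OC)c1OC | intermediate (not isolated)
6 | 1-[(2E,6E,10E)-geranylgeranyl]-2,3,4,5-tetramethoxy-6-methylbenzene | COc1c(OC)c(OC)c(C/C=C(\C)CC/C=C(\C)CC/C=C(\C)CCC=C(C)C)c(C)c1OC | intermediate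
7 | (2E,6E,10E,14E)-2,6,10,14-tetramethyl-16-(2,3,4,5-tetramethoxy-6-methylphenyl)hexadeca-2,6,10,14-tetraen-1-ol | COc1c(OC)c(OC)c(C/C=C(\C)CC/C=C(\C)CC/C=C(\C)CC/C=C(\C)CO)c(C)c1OC | intermediate
8 | 1-[(2E,6E,10E,14E)-16-bromo-3,7,11,15-tetramethylhexadeca-2,6,10,14-tetraen-1-yl]-2,3,4,5-tetramethoxy-6-methylbenzene | COc1c(OC)c(OC)c(C/C=C(\C)CC/C=C(\C)CC/C=C(\C)CC/C=C(\C)CBr)c(C)c1OC | intermediate
9 | N-tert-butyl imine of aldehyde 10 | COc1c(OC)c(OC)c(C/C=C(\C)CC/C=C(\C)CC/C=C(\C)CC/C=C(\C)CC/C=N/C(C)(C)C)c(C)c1OC | intermediate (not isolated)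
10 | (4E,8E,12E,16E)-4,8,12,16-tetramethyl-18-(2,3,4,5-tetramethoxy-6-methylphenyl)octadeca-4,8,12,16-tetraenal | COc1c(OC)c(OC)c(C/C=C(\C)CC/C=C(\C)CC/C=C(\C)CC/C=C(\C)CCC=O)c(C)c1OC | intermediate
11 | 1-[(2E,6E,10E,14E,18Z)-19-iodo-3,7,11,15-tetramethylicosa-2,6,10,14,18-pentaen-1-yl]-2,3,4,5-tetramethoxy-6-methylbenzene | COc1c(OC)c(OC)c(C/C=C(\C)CC/C=C(\C)CC/C=C(\C)CC/C=C(\C)CC/C=C(/C)I)c(C)c1OC | intermediate
12 | (2E,6E)-farnesol | OC/C=C(\C)CC/C=C(\C)CCC=C(C)C | starting material
13 | (2E,6E)-farnesyl tert-butyldimethylsilyl ether | CC(C)(C)[Si](C)(C)OC/C=C(\C)CC/C=C(\C)CCC=C(C)C | intermediate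
14 | (2E,6E,10E)-12-(tert-butyldimethylsilyloxy)-2,6,10-trimethyldodeca-2,6,10-trien-1-ol | CC(C)(C)[Si](C)(C)OC/C=C(\C)CC/C=C(\C)CC/C=C(\C)CO | intermediate
15 | (2E,6E,10E)-12-bromo-1-(tert-butyldimethylsilyloxy)-3,7,11-trimethyldodeca-2,6,10-triene | CC(C)(C)[Si](C)(C)OC/C=C(\C)CC/C=C(\C)CC/C=C(\C)CBr | intermediate
16 | (R)-citronellyl bromide, (6R)-8-bromo-2,6-dimethyloct-2-ene | C[C@H](CCC=C(C)C)CCBr | starting material
17 | (R)-citronellylmagnesium bromide | C[C@H](CCC=C(C)C)CC[Mg]Br | intermediate (not isolated)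
18 | tert-butyldimethylsilyl ether of (2E,6E,10E,15S)-3,7,11,15,19-pentamethylicosa-2,6,10,18-tetraen-1-ol | CC(C)(C)[Si](C)(C)OC/C=C(\C)CC/C=C(\C)CC/C=C(\C)CCC[C@H](C)CCC=C(C)C | intermediate
19 | (2E,6E,10E,15S)-3,7,11,15,19-pentamethylicosa-2,6,10,18-tetraen-1-ol | OC/C=C(\C)CC/C=C(\C)CC/C=C(\C)CCC[C@H](C)CCC=C(C)C | intermediate
20 | (2E,6E,10E,15S)-1-bromo-3,7,11,15,19-pentamethylicosa-2,6,10,18-tetraene | BrC/C=C(\C)CC/C=C(\C)CC/C=C(\C)CCC[C@H](C)CCC=C(C)C | intermediate
21 | 2-[(3E,7E,11E,16S)-4,8,12,16,20-pentamethylhenicosa-3,7,11,19-tetraen-1-yl]-4,4,5,5-tetramethyl-1,3,2-dioxaborolane | CC1(C)OB(CC/C=C(\C)CC/C=C(\C)CC/C=C(\C)CCC[C@H](C)CCC=C(C)C)OC1(C)C | intermediate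
22 | (18Z)-19-lithio analogue of 11 (lithium cis to the chain) | COc1c(OC)c(OC)c(C/C=C(\C)CC/C=C(\C)CC/C=C(\C)CC/C=C(\C)CC/C=C(/C)[Li])c(C)c1OC | intermediate (not isolated)
23 | lithium boronate complex: boron of 21 bonded to the alkenyl carbon of 22, boron cis to the ring-side chain | [Li+].COc1c(OC)c(OC)c(C/C=C(\C)CC/C=C(\C)CC/C=C(\C)CC/C=C(\C)CC/C=C(/C)[B-]2(CC/C=C(\C)CC/C=C(\C)CC/C=C(\C)CCC[C@H](C)CCC=C(C)C)OC(C)(C)C(C)(C)O2)c(C)c1OC | intermediate (not isolated)
24 | β-iodoboronic ester: C2 of the fifth unit carries iodine, C3 carries CH3, Bpin and the migrated tail; relative configuration (R*,R*) at these two carbons, formed from both alkene faces, one isomer drawn | COc1c(OC)c(OC)c(C/C=C(\C)CC/C=C(\C)CC/C=C(\C)CC/C=C(\C)CC[C@@H](I)[C@@](C)(B2OC(C)(C)C(C)(C)O2)CC/C=C(\C)CC/C=C(\C)CC/C=C(\C)CCC[C@H](C)CCC=C(C)C)c(C)c1OC | intermediate (not isolated)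
25 | 1-[(2E,6E,10E,14E,18E,22E,26E,30E,35S)-3,7,11,15,19,23,27,31,35,39-decamethyltetraconta-2,6,10,14,18,22,26,30,38-nonaen-1-yl]-2,3,4,5-tetramethoxy-6-methylbenzene | COc1c(OC)c(OC)c(C/C=C(\C)CC/C=C(\C)CC/C=C(\C)CC/C=C(\C)CC/C=C(\C)CC/C=C(\C)CC/C=C(\C)CC/C=C(\C)CCC[C@H](C)CCC=C(C)C)c(C)c1OC | intermediate
26 | 2,3-dimethoxy-5-methyl-6-[(2E,6E,10E,14E,18E,22E,26E,30E,35S)-3,7,11,15,19,23,27,31,35,39-decamethyltetraconta-2,6,10,14,18,22,26,30,38-nonaen-1-yl]cyclohexa-2,5-diene-1,4-dione | COC1=C(OC)C(=O)C(C/C=C(\C)CC/C=C(\C)CC/C=C(\C)CC/C=C(\C)CC/C=C(\C)CC/C=C(\C)CC/C=C(\C)CC/C=C(\C)CCC[C@H](C)CCC=C(C)C)=C(C)C1=O | target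

**Step count.** Total: 15 steps. Longest linear sequence: 9 steps (steps 7 to 15, from farnesol 12).

**Steps most likely to fail**

1. Step 14 (key step). What may go wrong: incomplete formation of the boronate complex at the hindered α-methylalkenyl carbon, consumption of iodine by the other alkenes, or leakage from the anti-migration/anti-elimination pathway that erodes the E geometry. The fallback sets out from aldehyde 10 and boronate 21 and returns at 25; it replaces the invertive boron chemistry by a stereoretentive palladium cross-coupling. Aldehyde 10 is converted with CBr4/PPh3 into the 1,1-dibromoalkene F1. Treatment with n-BuLi and then MeI (Corey–Fuchs sequence with methyl quench) gives the methyl alkyne F2. Hydrozirconation with Cp2Zr(H)Cl under equilibrating conditions (syn addition, zirconium at the methyl-bearing carbon) followed by iodine gives the (18E)-iodide F3. Boronate 21 is converted with KHF2 in MeOH/H2O into the potassium trifluoroborate F4. Suzuki–Miyaura coupling of F3 with F4 (Pd(dppf)Cl2, Cs2CO3, THF/H2O, 80 °C) proceeds with retention and should give 25.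

2. Step 3. What may go wrong: poor site selectivity of the allylic oxidation among the four trisubstituted alkenes and the doubly activated benzylic–allylic CH2, together with over-oxidation to the enal. The fallback sets out from 6 and returns at aldehyde 10, bypassing 7, 8 and 9; it builds the fourth alkene by a Claisen rearrangement instead of oxidising a methyl group. Terminal-selective bromohydrin formation (N-bromosuccinimide, THF/H2O, 0 °C) gives the bromohydrin F5, and K2CO3 in MeOH closes the terminal epoxide F6. Isomerisation with Al(O-i-Pr)3 in toluene at reflux gives the secondary allylic alcohol F7 with an isopropenyl group. Johnson–Claisen rearrangement (triethyl orthoacetate, cat. propionic acid, 140 °C; chair transition state, E alkene) gives the ethyl ester F8, and i-Bu2AlH in CH2Cl2 at −78 °C reduces it to 10.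

3. Step 6. What may go wrong: incomplete Z selectivity in the oxaphosphetane formation and decay of the iodo-ylide before it meets the aldehyde, which would carry the wrong alkene geometry into the key step. The fallback sets out from bromide 8 and returns at 11, bypassing 9 and 10; the geometry is set by a syn hydroalumination instead of a Wittig reaction. Alkylation of 8 with lithiated 1-(trimethylsilyl)propyne (n-BuLi, THF, −78 °C) gives the silyl enyne F9. cis-Hydroalumination (i-Bu2AlH, N-methylpyrrolidine, heptane, 60 °C; aluminium on the silyl-bearing carbon), then MeLi and MeI, gives the (Z)-vinylsilane F10 with silicon cis to the chain. Iododesilylation with N-iodosuccinimide in MeCN at 0 °C proceeds with retention and should give 11.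

**Further compounds**

F1 | step 14 | 1,1-dibromoalkene from aldehyde 10 | COc1c(OC)c(OC)c(C/C=C(\C)CC/C=C(\C)CC/C=C(\C)CC/C=C(\C)CCC=C(Br)Br)c(C)c1OC
F2 | step 14 | methyl alkyne, 1-[(2E,6E,10E,14E)-3,7,11,15-tetramethylicosa-2,6,10,14-tetraen-18-yn-1-yl]-2,3,4,5-tetramethoxy-6-methylbenzene | COc1c(OC)c(OC)c(C/C=C(\C)CC/C=C(\C)CC/C=C(\C)CC/C=C(\C)CCC#CC)c(C)c1OC
F3 | step 14 | (18E)-iodide, geometric isomer of 11 with iodine trans to the chain | COc1c(OC)c(OC)c(C/C=C(\C)CC/C=C(\C)CC/C=C(\C)CC/C=C(\C)CC/C=C(\C)I)c(C)c1OC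
F4 | step 14 | potassium [(3E,7E,11E,16S)-4,8,12,16,20-pentamethylhenicosa-3,7,11,19-tetraen-1-yl]trifluoroborate | [K+].F[B-](F)(F)CC/C=C(\C)CC/C=C(\C)CC/C=C(\C)CCC[C@H](C)CCC=C(C)C
F5 | step 3 | terminal bromohydrin of 6 (bromine on C14, hydroxyl on C15 of the side chain, racemic at C14) | COc1c(OC)c(OC)c(C/C=C(\C)CC/C=C(\C)CC/C=C(\C)CCC(Br)C(C)(C)O)c(C)c1OC
F6 | step 3 | terminal 14,15-epoxide of 6 (racemic) | COc1c(OC)c(OC)c(C/C=C(\C)CC/C=C(\C)CC/C=C(\C)CCC2OC2(C)C)c(C)c1OC
F7 | step 3 | secondary allylic alcohol with terminal isopropenyl group (racemic) | COc1c(OC)c(OC)c(C/C=C(\C)CC/C=C(\C)CC/C=C(\C)CCC(O)C(C)=C)c(C)c1OC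
F8 | step 3 | ethyl (4E,8E,12E,16E)-4,8,12,16-tetramethyl-18-(2,3,4,5-tetramethoxy-6-methylphenyl)octadeca-4,8,12,16-tetraenoate | COc1c(OC)c(OC)c(C/C=C(\C)CC/C=C(\C)CC/C=C(\C)CC/C=C(\C)CCC(=O)OCC)c(C)c1OC
F9 | step 6 | trimethylsilyl enyne from 8 and lithiated 1-(trimethylsilyl)propyne | COc1c(OC)c(OC)c(C/C=C(\C)CC/C=C(\C)CC/C=C(\C)CC/C=C(\C)CCC#C[Si](C)(C)C)c(C)c1OC
F10 | step 6 | (18Z)-19-trimethylsilyl analogue of 11 (silicon cis to the chain) | COc1c(OC)c(OC)c(C/C=C(\C)CC/C=C(\C)CC/C=C(\C)CC/C=C(\C)CC/C=C(/C)[Si](C)(C)C)c(C)c1OC
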